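Plan
1. Cuts: first the depside ester bond between O4 of ring B and the C1' carbonyl of ring A. Ring B is then traced back to the ring A acid (OMe exchanged for OH), so only one arene has to be built. That arene is cut at C5'–C6' and C3'–C4' into a 2-pyrone and 1,1-dimethoxyethene.
2. The pyrone is cut at C4–C5 and O1–C2 into benzyl 3-oxodecanoate and malonyl dichloride. The keto ester is cut at C2–C3 into octanoyl chloride and Meldrum's acid.
3. Enabling feature: in ring A the carboxyl-bearing C1' lies between oxygen-bearing C2' and heptyl-bearing C6', which maps onto C5, C4 and C6 of a 2-pyrone-5-carboxylate. The sole OMe sits on C4', para to C1', where the acetal carbon of the ketene acetal ends up, and C5'–H is its CH2 carbon.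
4. Forward order: C10 chain, then the pyrone ring, then benzenoid ring A (the pyrone ring is used up). One portion is then demethylated and benzyl-esterified to ring B, followed by ester coupling and hydrogenolysis.
5. Stereochemistry: the target has no stereocentre and no stereogenic double bond. The two bridgehead centres of the cycloadduct are transient and need no control.

Key step: step 5

Remark on locants: unprimed locants refer to ring B (the half with the free CO2H) and primed locants to ring A (the acyl half). Pyrone atoms are counted O1, C2(=O), C3 to C6.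

Step 1
Reactants: 1 octanoyl chloride; 2 Meldrum's acid (2,2-dimethyl-1,3-dioxane-4,6-dione)
Product: 3 5-(1-hydroxyoctylidene)-2,2-dimethyl-1,3-dioxane-4,6-dione
Conditions: pyridine (2 equiv), CH2Cl2, 0 °C → rt; 1 M HCl wash
Reagents that add atoms: none
Why: Meldrum's acid is acidic enough for pyridine to form its enolate, which the acid chloride C-acylates cleanly (acyl Meldrum's acid synthesis), and the product rests as a hydrogen-bonded enol that resists a second acylation.

Step 2
Reactants: 3 5-(1-hydroxyoctylidene)-2,2-dimethyl-1,3-dioxane-4,6-dione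
Product: 5 benzyl 3-oxodecanoate, via octanoylketene 4 (not isolated)
Conditions: BnOH (1.1 equiv), toluene, reflux
Reagents that add atoms: benzyl alcohol, OCc1ccccc1
Why: On heating, 3 fragments by a retro-(4+2) process with loss of acetone and CO2 to acylketene 4, which benzyl alcohol captures at the ketene carbon (acyl Meldrum's acid alcoholysis, the standard β-keto ester synthesis).

Step 3
Reactants: 5 benzyl 3-oxodecanoate; 6 malonyl dichloride
Product: 7 benzyl 6-heptyl-4-hydroxy-2-oxo-2H-pyran-5-carboxylate
Conditions: 6 (1.0 equiv, slow addition), ClCH2CH2Cl, 0 → 60 °C, N2 sweep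
Reagents that add atoms: none
Why: The enolised β-keto ester is a 1,3-C,O-bis-nucleophile and malonyl dichloride a 1,3-bis-electrophile, so C-acylation at C2 of 5 (pyrone C4–C5 bond) and O-acylation of the ketone enol (O1–C2 bond) close the lactone in the known cyclocondensation that gives 4-hydroxy-6-alkyl-2-pyrone-5-carboxylates, with HCl leaving as a gas and the benzyl ester untouched.

Step 4
Reactants: 7 benzyl 6-heptyl-4-hydroxy-2-oxo-2H-pyran-5-carboxylate
Product: 8 benzyl 4-(benzyloxy)-6-heptyl-2-oxo-2H-pyran-5-carboxylate
Conditions: BnBr (1.2 equiv), K2CO3 (1.5 equiv), DMF, rt → 50 °C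
Reagents that add atoms: benzyl bromide, BrCc1ccccc1
Why: The 4-OH of 7 is a vinylogous carboxylic acid that K2CO3 deprotonates fully, and Williamson-type alkylation of such pyronates in a dipolar aprotic solvent takes place at O4 to give the fully conjugated 4-alkoxy-2-pyrone.

Step 5
Reactants: 8 benzyl 4-(benzyloxy)-6-heptyl-2-oxo-2H-pyran-5-carboxylate; 9 1,1-dimethoxyethene
Product: 12 benzyl 2-(benzyloxy)-6-heptyl-4-methoxybenzoate, via bridged bicyclic lactone 10 (not isolated), via cyclohexadiene dimethyl acetal 11 (not isolated)
Conditions: 9 (10 equiv), mesitylene (about 1 M), base-washed sealed tube, 140–150 °C, 24–48 h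
Reagents that add atoms: none
Why: The electron-rich alkene 9 (HOMO) and the ester-bearing diene C3=C4–C5=C6 of pyrone 8 (LUMO) combine in an inverse-electron-demand Diels–Alder reaction that is concerted but strongly asynchronous, the CH2 terminus of 9 bonding first to pyrone C6 (bond C5'–C6') and the acetal carbon then to C3 (bond C3'–C4'), which gives bridged lactone 10. At the reaction temperature 10 expels CO2 by a retro-(4+2) reaction to give 11, and 1,2-elimination of methanol from the CH2–C(OMe)2 unit of 11 aromatises it to 12, so ring A is closed by an intermolecular (4+2) annulation of four pyrone carbons with the two alkene carbons and not by cyclisation of a chain. The closest known reaction type is the conversion of 2-pyrone-5-carboxylates and of 6-alkyl-2-pyrone-3-carboxylates into methoxybenzoates with this same ketene acetal. The selectivity needed is regiochemical: C6 is both the β-carbon of the C5 acrylate unit and the far end of the dienyl lactone and is therefore the most electrophilic diene terminus, while the C4 benzyloxy group makes C3 the electron-rich terminus, so both effects pair C6 with the nucleophilic CH2 and C3 with the cation-like acetal carbon and place OMe para to the ester. The two bridgehead centres of 10 form as a racemate, are tied to each other by the bicycle and disappear on aromatisation, so no stereocontrol is required. Because the C4 donor and the C6 chain make 8 less electrophilic than the usual substrates, the step specifies a large excess of 9, high concentration, acid-free glass (to prevent acid-induced polymerisation of 9) and prolonged heating.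

Step 6
Reactants: 12 benzyl 2-(benzyloxy)-6-heptyl-4-methoxybenzoate
Product: 13 6-heptyl-2-hydroxy-4-methoxybenzoic acid (ring A acid)
Conditions: H2 (1 atm), 10% Pd/C, EtOAc–EtOH, rt
Reagents that add atoms: none
Why: Catalytic hydrogenolysis cleaves both benzylic C–O bonds (the ether and the hindered ester alike) under neutral conditions that leave the aryl methyl ether, the arene and the salicylic acid unit intact.

Step 7
Reactants: 13 6-heptyl-2-hydroxy-4-methoxybenzoic acid (one portion)
Product: 14 6-heptyl-2,4-dihydroxybenzoic acid
Conditions: BBr3 (4 equiv), CH2Cl2, −78 °C → rt; ice–water, work-up kept cold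
Reagents that add atoms: none
Why: In this BBr3 ether cleavage boron coordinates to the C4 methoxy oxygen and bromide attacks the methyl group by SN2, and running it after the benzyl groups are gone avoids Friedel–Crafts benzylation of the resorcinol ring while the cold work-up guards against decarboxylation.

Step 8
Reactants: 14 6-heptyl-2,4-dihydroxybenzoic acid
Product: 15 benzyl 6-heptyl-2,4-dihydroxybenzoate (ring B phenol)
Conditions: BnBr (1.05 equiv), KHCO3 (1.2 equiv), DMF, rt
Reagents that add atoms: benzyl bromide, BrCc1ccccc1
Why: KHCO3 ionises only the carboxylic acid, so SN2 alkylation of the carboxylate by benzyl bromide (chemoselective carboxylate O-alkylation, standard for resorcylic acids) esterifies 14 without touching either phenol.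

Step 9
Reactants: 13 6-heptyl-2-hydroxy-4-methoxybenzoic acid; 15 benzyl 6-heptyl-2,4-dihydroxybenzoate
Product: 17 benzyl 6-heptyl-4-[(6-heptyl-2-hydroxy-4-methoxybenzoyl)oxy]-2-hydroxybenzoate, via mixed trifluoroacetic anhydride 16 (not isolated)
Conditions: (CF3CO)2O (excess), toluene, rt; aqueous NaHCO3 work-up
Reagents that add atoms: trifluoroacetic anhydride, O=C(OC(=O)C(F)(F)F)C(F)(F)F (its CF3CO group stands only in 16; none of its atoms remain in 17)
Why: Trifluoroacetic anhydride turns 13 into mixed anhydride 16, which acylates the C4 hydroxyl of 15 (the classical depside esterification), while the C2 hydroxyl of 15 and the C2' hydroxyl of 13 are held back by hydrogen bonds to the neighbouring carbonyl groups and by ortho crowding.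

Step 10
Reactants: 17 benzyl 6-heptyl-4-[(6-heptyl-2-hydroxy-4-methoxybenzoyl)oxy]-2-hydroxybenzoate
Product: 18 6-heptyl-4-[(6-heptyl-2-hydroxy-4-methoxybenzoyl)oxy]-2-hydroxybenzoic acid (target CNP0234711.0)
Conditions: H2 (1 atm), 10% Pd/C, EtOAc, rt
Reagents that add atoms: none
Why: Hydrogenolysis of the benzyl ester is neutral and leaves the aryl ester link, the methyl ether and the phenols alone, which avoids any hydrolytic step that would cut the depside bond.

Compound list
1 | octanoyl chloride | CCCCCCCC(=O)Cl | starting material
2 | Meldrum's acid (2,2-dimethyl-1,3-dioxane-4,6-dione) | CC1(C)OC(=O)CC(=O)O1 | starting material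
3 | 5-(1-hydroxyoctylidene)-2,2-dimethyl-1,3-dioxane-4,6-dione | CCCCCCCC(O)=C1C(=O)OC(C)(C)OC1=O | intermediate
4 | 3-oxodec-1-en-1-one (octanoylketene, not isolated) | CCCCCCCC(=O)C=C=O | intermediate
5 | benzyl 3-oxodecanoate | CCCCCCCC(=O)CC(=O)OCc1ccccc1 | intermediate
6 | malonyl dichloride | O=C(Cl)CC(=O)Cl | starting material
7 | benzyl 6-heptyl-4-hydroxy-2-oxo-2H-pyran-5-carboxylate | CCCCCCCc1oc(=O)cc(O)c1C(=O)OCc1ccccc1 | intermediate
8 | benzyl 4-(benzyloxy)-6-heptyl-2-oxo-2H-pyran-5-carboxylate | CCCCCCCc1oc(=O)cc(OCc2ccccc2)c1C(=O)OCc1ccccc1 | intermediate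
9 | 1,1-dimethoxyethene | C=C(OC)OC | starting material
10 | benzyl 5-(benzyloxy)-1-heptyl-8,8-dimethoxy-3-oxo-2-oxabicyclo[2.2.2]oct-5-ene-6-carboxylate (bridged bicyclic lactone; racemic, one enantiomer drawn; not isolated) | CCCCCCC[C@]12CC(OC)(OC)[C@H](C(=O)O1)C(OCc1ccccc1)=C2C(=O)OCc1ccccc1 | intermediate
11 | benzyl 6-(benzyloxy)-2-heptyl-4,4-dimethoxycyclohexa-1,5-diene-1-carboxylate (not isolated) | CCCCCCCC1=C(C(=O)OCc2ccccc2)C(OCc2ccccc2)=CC(OC)(OC)C1 | intermediate
12 | benzyl 2-(benzyloxy)-6-heptyl-4-methoxybenzoate | CCCCCCCc1cc(OC)cc(OCc2ccccc2)c1C(=O)OCc1ccccc1 | intermediate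
13 | 6-heptyl-2-hydroxy-4-methoxybenzoic acid | CCCCCCCc1cc(OC)cc(O)c1C(=O)O | intermediate
14 | 6-heptyl-2,4-dihydroxybenzoic acid | CCCCCCCc1cc(O)cc(O)c1C(=O)O | intermediate
15 | benzyl 6-heptyl-2,4-dihydroxybenzoate | CCCCCCCc1cc(O)cc(O)c1C(=O)OCc1ccccc1 | intermediate
16 | 6-heptyl-2-hydroxy-4-methoxybenzoic trifluoroacetic anhydride (not isolated) | CCCCCCCc1cc(OC)cc(O)c1C(=O)OC(=O)C(F)(F)F | intermediate
17 | benzyl 6-heptyl-4-[(6-heptyl-2-hydroxy-4-methoxybenzoyl)oxy]-2-hydroxybenzoate | CCCCCCCc1cc(OC(=O)c2c(O)cc(OC)cc2CCCCCCC)cc(O)c1C(=O)OCc1ccccc1 | intermediate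
18 | 6-heptyl-4-[(6-heptyl-2-hydroxy-4-methoxybenzoyl)oxy]-2-hydroxybenzoic acid | CCCCCCCc1cc(OC(=O)c2c(O)cc(OC)cc2CCCCCCC)cc(O)c1C(=O)O | target

Total step count: 10.
Longest linear sequence: 10 steps (1 → 3 → 5 → 7 → 8 → 12 → 13 → 14 → 15 → 17 → 18). Compound 13 enters twice, once as ring A and once as the source of ring B.

Steps most likely to fail

Step 5.
- **Risk:** The cycloaddition may be too slow. The C4 donor raises the diene LUMO, and the C5 ester, crowded on both sides, is twisted out of conjugation. Thermal oligomerisation of the ketene acetal and slow decay of the pyrone could then outrun ring formation.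
- **Fallback (sets out from 1, comes back at 14 and, by way of 15, at 13):** The arene is made by aldol closure of a tetraketide instead of a cycloaddition.
  - Methanolysis of 1 (MeOH, Et3N) gives methyl octanoate F1.
  - The dianion of commercial 4-hydroxy-6-methyl-2H-pyran-2-one (LiN(iPr)2, THF, −78 °C) is acylated at its C6 methyl carbon by F1 to give 4-hydroxy-6-(2-oxononyl)-2H-pyran-2-one F2.
  - Aqueous KOH opens the lactone. An intramolecular aldol condensation between the carboxyl-bearing methylene carbon and the chain ketone, followed by dehydration, then closes the ring to 14.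
  - Compound 14 goes on to 15 as in step 8.
  - Selective methylation of the unchelated C4 hydroxyl of 15 (MeI, K2CO3, acetone) gives benzyl 6-heptyl-2-hydroxy-4-methoxybenzoate F3, and hydrogenolysis (H2, Pd/C) gives 13.

Step 3.
- **Risk:** The double acylation may not stop at the monocyclic stage. A second molecule of the bis-acid chloride could annulate C3 and the 4-OH of the product. Acylation at oxygen could also stall without ring closure, or HCl could erode the benzyl ester.
- **Fallback (sets out from 5, comes back at 7):** The two acylations are carried out one after the other with a reagent that has only one acid chloride.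
  - The magnesium enolate of 5 (MgCl2, pyridine, CH2Cl2, 0 °C) is C-acylated with methyl 3-chloro-3-oxopropanoate to give 1-benzyl 5-methyl 2-octanoyl-3-oxopentanedioate F4.
  - Base-induced enol lactonisation (DBU, toluene, reflux), the usual closure of 3,5-dioxo esters to 4-hydroxy-2-pyrones, expels methanol and gives 7.

Step 7.
- **Risk:** The very electron-rich acid may lose CO2 by protodecarboxylation under the Lewis and Brønsted acidic conditions. Demethylation may also stall once boron is chelated by the salicylate unit.
- **Fallback (sets out from 13, comes back at 14):** The loss of CO2 is accepted and the carboxyl group is put back afterwards.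
  - Hot 48% HBr in acetic acid demethylates and decarboxylates 13 to give 5-heptylbenzene-1,3-diol F5.
  - Carboxylation ortho to a phenol with methoxymagnesium methyl carbonate (MeOMgOCO2Me, DMF, 120 °C; cold dilute HCl), a Kolbe–Schmitt-type reaction in use for 5-alkylresorcinols, gives 14.

Further compounds
F1 | step 5 | methyl octanoate | CCCCCCCC(=O)OC
F2 | step 5 | 4-hydroxy-6-(2-oxononyl)-2H-pyran-2-one | CCCCCCCC(=O)Cc1cc(O)cc(=O)o1
F3 | step 5 | benzyl 6-heptyl-2-hydroxy-4-methoxybenzoate | CCCCCCCc1cc(OC)cc(O)c1C(=O)OCc1ccccc1
F4 | step 3 | 1-benzyl 5-methyl 2-octanoyl-3-oxopentanedioate | CCCCCCCC(=O)C(C(=O)OCc1ccccc1)C(=O)CC(=O)OC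
F5 | step 7 | 5-heptylbenzene-1,3-diol | CCCCCCCc1cc(O)cc(O)c1
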